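- Every molecule of starting material I charged stayed on the count, held by some species with one side product as two, so I asked how fast target multiplies against how fast it leaves.

| flask | starting material | time | remark |
|---|---|---|---|
| theta | 0.050 M | 1.5 h | a closed flask charged with all of it at once and left for 1.5 h |
| epsilon | 0.050 M |  | one stirred flow tank at steady state, fed with the mixture as stated, mean residence time 1.5 h |

1. the set-up with the highest amount of target at the outlet or at the end, in percent of the starting material put in ("none" if the first two lie within 2 percentage points) (theta / epsilon / none)
2. amount of target at the outlet or at the end, in percent of the starting material put in, theta
3. amount of target at the outlet or at the end, in percent of the starting material put in, epsilon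

- percentages count the starting material that a species holds: one side product counts as two
- the stated concentrations are those of everything mixed, before any reaction; amounts are the same in each set-up
- run time (theta): 1.5 h

- At the charged level, each target made another at 0.0498 /min. The side step took it at 0.002355 /min and the over-reaction at 0.00103 /min, which I treated as corrections, leaving a pseudo-first-order net growth constant g of 0.0465 /min.
- I folded this into G, the net growth constant times the time of stay, the number of e-fold multiplications of target in that time: 4.18.
- In closed flask theta, the uncatalysed step seeds target with constant 9.19 × 10⁻⁶ /min, and exp(G) amplifies the seed 65.4-fold, so target is the seed constant over g, times that amplification less one: 1.28 %.
- In tank epsilon, target at the charged level grows faster than it washes out, so G says the tank ignites, but one number was not enough for the yield, since the tank runs below the charged level. I dropped the seed and let each target just replace itself, which puts starting material at 0.0128 M; its balance then gives target 62.0 %.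
- My choice was epsilon.
- The forecast gave epsilon, with 1.26 % for theta (1.1 % to 1.4 %) and 62 % for epsilon (60.5 % to 63.5 %), holding of the tank that “since the residence time exceeds the washout threshold it has only the ignited steady state”.

    starting material + target → 2 target (k1 = 0.997 /M/min)
    starting material → target (k2 = 9.19 × 10⁻⁶ /min)
    target → over-reaction product (k3 = 0.00103 /min)
    starting material + target → side product (k4 = 0.0471 /M/min)

- The simulation gave epsilon, with 1.26 % in theta and 62.0 % in epsilon. Closed flask theta ended with 98.6 % of its starting material, close to the charged level that G assumes. With the target-catalysed step struck out of theta, G became a loss of 0.305, and the same expression, seed over net constant, gave 0.0713 %; that run of theta ended at 0.0713 % target.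

All constants were set for the occasion; what happens was integrated by code.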